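**Plan**
Locants: C7′ is the ArCH–O carbon, C8′ the CH–CH3 carbon, C8 the ring CH that carries the benzylic C7H2, and C9 the OCH2. Ring A is the phenolic ring and ring B the trimethoxy ring.
Retrosynthesis: cut the biaryl bond (ring A C2 to ring B C2′) and return C9 to a lactone carbonyl. Then cut C7–C8 and C8′–CH3 together, then the butenolide C=C, the acrylate C–O and the C7′–vinyl bond.
Enabling feature: the tetrahydrofuran (O, C7′, C8′, C8, C9) has aryl, methyl and benzyl on the adjacent carbons C7′, C8′ and C8, each trans to its neighbour. A 5-aryl butenolide with C9 as carbonyl gives exactly this when a methyl nucleophile and then a benzyl electrophile each enter anti to the group already present.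
Forward: the five-membered ring is made first as a butenolide by metathesis, decorated in one flask, and reduced to the tetrahydrofuran. The eight-membered ring is closed last by oxidative biaryl coupling, and the tosylate is then removed.
Stereochemistry: C7′ comes from a lipase resolution of the aryl vinyl carbinol; C8′ and C8 are relayed from it in the key step.

Key step: step 9

Remark: the structure given defines three stereocentres and no biaryl axis. The axis is assumed to adopt the one helicity that the bicyclic bridge allows, so no axis descriptor is written.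

**Step 1**
Reactants: 1 3,4,5-trimethoxybenzaldehyde; 2 vinylmagnesium bromide
Product: 3 rac-1-(3,4,5-trimethoxyphenyl)prop-2-en-1-ol
Conditions: CH2=CHMgBr (1.2 equiv), THF, 0 °C; aq NH4Cl
Reagents that add atoms: none
Why: Grignard 1,2-addition to a non-enolisable aryl aldehyde gives the allylic alcohol, whose carbinol carbon (later C7′) is formed racemic and is resolved in step 2.

**Step 2**
Reactants: 3 rac-1-(3,4,5-trimethoxyphenyl)prop-2-en-1-ol
Product: 4 (R)-1-(3,4,5-trimethoxyphenyl)prop-2-en-1-yl acetate
Conditions: Novozym 435 (immobilised Candida antarctica lipase B), vinyl acetate, t-BuOMe, 30 °C, stopped near half conversion; chromatography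
Reagents that add atoms: vinyl acetate, CC(=O)OC=C
Why: Lipase-catalysed kinetic resolution by irreversible transesterification, in which the empirical size rule for secondary alcohols (aryl large, vinyl medium) predicts acylation of the R enantiomer, so C7′ is set here and the S alcohol stays behind; the assignment should be confirmed on 5 before going on.

**Step 3**
Reactants: 4 (R)-1-(3,4,5-trimethoxyphenyl)prop-2-en-1-yl acetate
Product: 5 (R)-1-(3,4,5-trimethoxyphenyl)prop-2-en-1-ol
Conditions: K2CO3 (cat.), MeOH, 0 °C → rt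
Reagents that add atoms: none
Why: Base-catalysed methanolysis cleaves the ester at the acyl carbon, so the C–O bond at the stereocentre is not touched and the configuration is kept.

**Step 4**
Reactants: 5 (R)-1-(3,4,5-trimethoxyphenyl)prop-2-en-1-ol; 6 acryloyl chloride
Product: 7 (R)-1-(3,4,5-trimethoxyphenyl)prop-2-en-1-yl acrylate
Conditions: Et3N, CH2Cl2, 0 °C
Reagents that add atoms: none
Why: O-acylation of a secondary alcohol with an acid chloride, an acyl transfer that leaves the stereocentre untouched.

**Step 5**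
Reactants: 7 (R)-1-(3,4,5-trimethoxyphenyl)prop-2-en-1-yl acrylate
Product: 8 (R)-5-(3,4,5-trimethoxyphenyl)furan-2(5H)-one
Conditions: second-generation Grubbs catalyst (H2IMes)(PCy3)Cl2Ru=CHPh (5 mol %), CH2Cl2 (0.01 M), 40 °C
Reagents that add atoms: none
Why: Ring-closing metathesis of an allyl acrylate to a butenolide, with the carbene loading on the electron-rich vinyl group and closing onto the acrylate with loss of ethene under neutral conditions that spare the acidic C7′–H.

**Step 6**
Reactants: 9 3-hydroxy-4,5-dimethoxybenzaldehyde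
Product: 10 5-formyl-2,3-dimethoxyphenyl 4-methylbenzenesulfonate
Conditions: TsCl, Et3N, 4-(dimethylamino)pyridine (cat.), CH2Cl2, 0 °C → rt
Reagents that add atoms: p-toluenesulfonyl chloride, Cc1ccc(cc1)S(=O)(=O)Cl
Why: Sulfonylation of the phenol gives a protecting group without acidic hydrogen that also deactivates the ring A position para to it, which later steers the biaryl coupling to C2.

**Step 7**
Reactants: 10 5-formyl-2,3-dimethoxyphenyl 4-methylbenzenesulfonate
Product: 11 5-(hydroxymethyl)-2,3-dimethoxyphenyl 4-methylbenzenesulfonate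
Conditions: NaBH4, MeOH–THF, 0 °C
Reagents that add atoms: none
Why: Borohydride reduction of an aryl aldehyde, to which the aryl sulfonate is inert.

**Step 8**
Reactants: 11 5-(hydroxymethyl)-2,3-dimethoxyphenyl 4-methylbenzenesulfonate
Product: 12 5-(bromomethyl)-2,3-dimethoxyphenyl 4-methylbenzenesulfonate
Conditions: PBr3, CH2Cl2, 0 °C
Reagents that add atoms: phosphorus tribromide, BrP(Br)Br
Why: A benzylic alcohol is converted into the bromide through its phosphite ester and SN2 displacement by bromide.

**Step 9**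
Reactants: 8 (R)-5-(3,4,5-trimethoxyphenyl)furan-2(5H)-one; 12 5-(bromomethyl)-2,3-dimethoxyphenyl 4-methylbenzenesulfonate
Product: 14 (3R,4R,5R)-3-[4,5-dimethoxy-3-(tosyloxy)benzyl]-4-methyl-5-(3,4,5-trimethoxyphenyl)dihydrofuran-2(3H)-one, via lithium lactone enolate 13 (not isolated)
Conditions: Me2CuLi (1.2 equiv, from CuI and 2 MeLi), Et2O, −78 °C; then 12 (1.5 equiv), THF–HMPA, −78 → −20 °C; aq NH4Cl/NH3
Reagents that add atoms: lithium dimethylcuprate, [Li+].C[Cu-]C (made in the flask from methyllithium, [Li]C, and CuI)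
Why: The cuprate transfers methyl to C8′, the β-carbon of butenolide 8, through a copper π-complex and a trivalent-copper β-adduct that reductively eliminates to leave lithium enolate 13, which then displaces bromide from 12 by SN2 at C8 and so forms C7–C8. The closest known reaction type is the tandem conjugate addition and enolate alkylation (three-component coupling) of 5-substituted butenolides and cyclic enones. No ring closes; the lactone already holds the five ring atoms of the later tetrahydrofuran, with C9 as the carbonyl carbon. C8′ is controlled by the C7′ aryl group, which shields one face of the flat butenolide so that methyl enters anti to it; C8 is controlled by the new C8′ methyl, the planar enolate being benzylated on the face away from it, which gives the trans,trans array. The step needs 1,4- over 1,2-addition, C- over O-alkylation and no removal of the acidic C7′ proton; the soft, weakly basic cuprate at −78 °C, the reactive benzylic bromide with hexamethylphosphoramide, and the absence of acidic hydrogen in tosylate 12 should secure these.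

**Step 10**
Reactants: 14 (3R,4R,5R)-3-[4,5-dimethoxy-3-(tosyloxy)benzyl]-4-methyl-5-(3,4,5-trimethoxyphenyl)dihydrofuran-2(3H)-one
Product: 15 (3R,4R,5R)-3-[4,5-dimethoxy-3-(tosyloxy)benzyl]-4-methyl-5-(3,4,5-trimethoxyphenyl)tetrahydrofuran-2-ol (both C2 epimers)
Conditions: i-Bu2AlH (1.1 equiv), CH2Cl2, −78 °C; aq potassium sodium tartrate
Reagents that add atoms: none
Why: Partial reduction of a lactone to the lactol, whose tetrahedral aluminium alkoxide persists at −78 °C; the aryl tosylate and the three stereocentres are untouched, and the anomeric mixture at C9 is irrelevant because C9 becomes CH2.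

**Step 11**
Reactants: 15 the lactol
Product: 16 (2R,3R,4R)-4-[4,5-dimethoxy-3-(tosyloxy)benzyl]-3-methyl-2-(3,4,5-trimethoxyphenyl)tetrahydrofuran
Conditions: Et3SiH (3 equiv), BF3·OEt2 (2 equiv), CH2Cl2, −78 → −40 °C
Reagents that add atoms: none
Why: Ionic hydrogenation of a lactol, in which BF3 ionises the anomeric C9–OH and Et3SiH delivers hydride to the resulting cyclic oxocarbenium carbon; C9 becomes CH2 without a new stereocentre, and the low temperature should keep the benzylic C7′–O bond intact.

**Step 12**
Reactants: 16 the tetrahydrofuran tosylate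
Product: 17 O-tosyl derivative of the target (ring A C2 bonded to ring B C2′; 7′R,8R,8′R)
Conditions: PhI(OCOCF3)2 (1.1 equiv), BF3·OEt2 (2 equiv), CH2Cl2 (0.005 M), −40 °C
Reagents that add atoms: none
Why: Non-phenolic oxidative biaryl coupling with a trivalent-iodine reagent, in which the electron-rich ring B is oxidised to its radical cation and is attacked by ring A through C2 (para to the 5-methoxy group, whereas C6 lies para to the deactivating sulfonate); the cis-disposed aryl and benzyl groups on the tetrahydrofuran allow the eight-membered ring to close, and the two ortho positions of ring B are equivalent.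

**Step 13**
Reactants: 17 the bridged biaryl tosylate
Product: 18 the target, (7′R,8R,8′R)-7′,9-epoxy dibenzocyclooctadiene phenol (CNP0322364.1)
Conditions: KOH, MeOH–dioxane–H2O, 80 °C; then aq HCl to pH 5
Reagents that add atoms: none
Why: Hydroxide attacks sulfur of the aryl sulfonate and releases the phenoxide; the substrate has no epimerisable centre and no other base-labile group.

**Compound list**
1 | 3,4,5-trimethoxybenzaldehyde | COc1cc(C=O)cc(OC)c1OC | starting material
2 | vinylmagnesium bromide | C=C[Mg]Br | starting material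
3 | rac-1-(3,4,5-trimethoxyphenyl)prop-2-en-1-ol | COc1cc(cc(OC)c1OC)C(O)C=C | intermediate
4 | (R)-1-(3,4,5-trimethoxyphenyl)prop-2-en-1-yl acetate | COc1cc(cc(OC)c1OC)[C@@H](C=C)OC(C)=O | intermediate
5 | (R)-1-(3,4,5-trimethoxyphenyl)prop-2-en-1-ol | COc1cc(cc(OC)c1OC)[C@@H](C=C)O | intermediate
6 | acryloyl chloride | C=CC(=O)Cl | starting material
7 | (R)-1-(3,4,5-trimethoxyphenyl)prop-2-en-1-yl acrylate | COc1cc(cc(OC)c1OC)[C@@H](C=C)OC(=O)C=C | intermediate
8 | (R)-5-(3,4,5-trimethoxyphenyl)furan-2(5H)-one | COc1cc(cc(OC)c1OC)[C@@H]1OC(=O)C=C1 | intermediate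
9 | 3-hydroxy-4,5-dimethoxybenzaldehyde | COc1cc(C=O)cc(O)c1OC | starting material
10 | 5-formyl-2,3-dimethoxyphenyl 4-methylbenzenesulfonate | COc1cc(C=O)cc(OS(=O)(=O)c2ccc(C)cc2)c1OC | intermediate
11 | 5-(hydroxymethyl)-2,3-dimethoxyphenyl 4-methylbenzenesulfonate | COc1cc(CO)cc(OS(=O)(=O)c2ccc(C)cc2)c1OC | intermediate
12 | 5-(bromomethyl)-2,3-dimethoxyphenyl 4-methylbenzenesulfonate | COc1cc(CBr)cc(OS(=O)(=O)c2ccc(C)cc2)c1OC | intermediate
13 | lithium (4R,5R)-4-methyl-5-(3,4,5-trimethoxyphenyl)-4,5-dihydrofuran-2-olate (not isolated) | COc1cc(cc(OC)c1OC)[C@@H]1OC([O-])=C[C@H]1C.[Li+] | intermediate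
14 | (3R,4R,5R)-3-[4,5-dimethoxy-3-(tosyloxy)benzyl]-4-methyl-5-(3,4,5-trimethoxyphenyl)dihydrofuran-2(3H)-one | COc1cc(cc(OC)c1OC)[C@@H]1OC(=O)[C@H](Cc2cc(OC)c(OC)c(OS(=O)(=O)c3ccc(C)cc3)c2)[C@H]1C | intermediate
15 | (3R,4R,5R)-3-[4,5-dimethoxy-3-(tosyloxy)benzyl]-4-methyl-5-(3,4,5-trimethoxyphenyl)tetrahydrofuran-2-ol, C2 epimers | COc1cc(cc(OC)c1OC)[C@@H]1OC(O)[C@H](Cc2cc(OC)c(OC)c(OS(=O)(=O)c3ccc(C)cc3)c2)[C@H]1C | intermediate
16 | (2R,3R,4R)-4-[4,5-dimethoxy-3-(tosyloxy)benzyl]-3-methyl-2-(3,4,5-trimethoxyphenyl)tetrahydrofuran | COc1cc(cc(OC)c1OC)[C@@H]1OC[C@H](Cc2cc(OC)c(OC)c(OS(=O)(=O)c3ccc(C)cc3)c2)[C@H]1C | intermediate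
17 | O-tosyl derivative of the target, (7′R,8R,8′R) | COc1cc2c(c(OS(=O)(=O)c3ccc(C)cc3)c1OC)-c1c(cc(OC)c(OC)c1OC)[C@@H]1OC[C@H](C2)[C@H]1C | intermediate
18 | target CNP0322364.1, (7′R,8R,8′R) | COc1cc2c(c(O)c1OC)-c1c(cc(OC)c(OC)c1OC)[C@@H]1OC[C@H](C2)[C@H]1C | target

**Count**
Total steps: 13. Longest linear sequence: 10 steps (steps 1–5 and 9–13); the ring A branch (steps 6–8) joins at step 9.

**Steps most likely to fail**

Step 12, the oxidative biaryl coupling. Ring A may attack through C6 instead of C2, the trimethoxyarene may be over-oxidised, or intermolecular coupling may outrun closure of the strained eight-membered ring. The fallback is a regiodefined reductive coupling of two aryl halides; it sets out from 9 and comes back at 17.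
- Bromination of 9 (Br2, NaOAc, AcOH), ortho to the phenol and para to the 5-methoxy group, should give 2-bromo-3-hydroxy-4,5-dimethoxybenzaldehyde F1.
- Tosylation as in step 6 gives 2-bromo-4,5-dimethoxy-3-(tosyloxy)benzaldehyde F2, NaBH4 gives [2-bromo-4,5-dimethoxy-3-(tosyloxy)phenyl]methanol F3, and PBr3 gives 2-bromo-4,5-dimethoxy-3-(tosyloxy)benzyl bromide F4.
- The key step is run unchanged with 8 and F4, through enolate 13, to the bromo lactone F5.
- i-Bu2AlH gives the bromo lactol F6, and Et3SiH with BF3·OEt2 gives the bromo tetrahydrofuran F7.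
- N-Iodosuccinimide with catalytic CF3CO2H iodinates ring B at one of its two equivalent free positions to give the bromo iodide F8; ring A is deactivated by bromine and sulfonate.
- An intramolecular Ullmann coupling (activated Cu powder, zerovalent copper, DMF, 130 °C) joins the two halogen-bearing carbons and returns to the route at 17.

Step 9, the tandem addition and benzylation. The copper-bound enolate may be benzylated too slowly, so that proton transfer, O-alkylation or coupling of residual methylcopper species with 12 takes over. The fallback separates the two bond formations; it sets out from 8 and comes back at 14. Me2CuLi in Et2O at −78 °C followed by an NH4Cl quench gives (4R,5R)-4-methyl-5-(3,4,5-trimethoxyphenyl)dihydrofuran-2(3H)-one F9. LiN(SiMe3)2 in THF at −78 °C then regenerates enolate 13 free of copper, and 12 alkylates it anti to the methyl group to give 14.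

Step 11, the lactol reduction. BF3 may ionise the benzylic C7′–O bond of the electron-rich aryl ether as well as the anomeric C9–OH, with epimerisation at C7′ or reductive opening of the ring. The fallback closes the ring without Lewis acid and never breaks the C7′–O bond; it sets out from 14 and comes back at 16. LiBH4 in THF opens the lactone to (1R,2R,3R)-3-[4,5-dimethoxy-3-(tosyloxy)benzyl]-2-methyl-1-(3,4,5-trimethoxyphenyl)butane-1,4-diol F10. MsCl and Et3N in CH2Cl2 at −20 °C sulfonylate the primary hydroxyl to the primary monomesylate F11, which is not isolated: on warming, the benzylic hydroxyl displaces the mesylate at C9 (5-exo-tet) and gives 16.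

**Further compounds**
F1 | step 12 | 2-bromo-3-hydroxy-4,5-dimethoxybenzaldehyde | COc1cc(C=O)c(Br)c(O)c1OC
F2 | step 12 | 2-bromo-4,5-dimethoxy-3-(tosyloxy)benzaldehyde | COc1cc(C=O)c(Br)c(OS(=O)(=O)c2ccc(C)cc2)c1OC
F3 | step 12 | [2-bromo-4,5-dimethoxy-3-(tosyloxy)phenyl]methanol | COc1cc(CO)c(Br)c(OS(=O)(=O)c2ccc(C)cc2)c1OC
F4 | step 12 | 2-bromo-4,5-dimethoxy-3-(tosyloxy)benzyl bromide | COc1cc(CBr)c(Br)c(OS(=O)(=O)c2ccc(C)cc2)c1OC
F5 | step 12 | (3R,4R,5R)-3-[2-bromo-4,5-dimethoxy-3-(tosyloxy)benzyl]-4-methyl-5-(3,4,5-trimethoxyphenyl)dihydrofuran-2(3H)-one | COc1cc(cc(OC)c1OC)[C@@H]1OC(=O)[C@H](Cc2cc(OC)c(OC)c(OS(=O)(=O)c3ccc(C)cc3)c2Br)[C@H]1C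
F6 | step 12 | (3R,4R,5R)-3-[2-bromo-4,5-dimethoxy-3-(tosyloxy)benzyl]-4-methyl-5-(3,4,5-trimethoxyphenyl)tetrahydrofuran-2-ol, C2 epimers | COc1cc(cc(OC)c1OC)[C@@H]1OC(O)[C@H](Cc2cc(OC)c(OC)c(OS(=O)(=O)c3ccc(C)cc3)c2Br)[C@H]1C
F7 | step 12 | (2R,3R,4R)-4-[2-bromo-4,5-dimethoxy-3-(tosyloxy)benzyl]-3-methyl-2-(3,4,5-trimethoxyphenyl)tetrahydrofuran | COc1cc(cc(OC)c1OC)[C@@H]1OC[C@H](Cc2cc(OC)c(OC)c(OS(=O)(=O)c3ccc(C)cc3)c2Br)[C@H]1C
F8 | step 12 | (2R,3R,4R)-4-[2-bromo-4,5-dimethoxy-3-(tosyloxy)benzyl]-2-(2-iodo-3,4,5-trimethoxyphenyl)-3-methyltetrahydrofuran | COc1cc(c(I)c(OC)c1OC)[C@@H]1OC[C@H](Cc2cc(OC)c(OC)c(OS(=O)(=O)c3ccc(C)cc3)c2Br)[C@H]1C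
F9 | step 9 | (4R,5R)-4-methyl-5-(3,4,5-trimethoxyphenyl)dihydrofuran-2(3H)-one | COc1cc(cc(OC)c1OC)[C@@H]1OC(=O)C[C@H]1C
F10 | step 11 | (1R,2R,3R)-3-[4,5-dimethoxy-3-(tosyloxy)benzyl]-2-methyl-1-(3,4,5-trimethoxyphenyl)butane-1,4-diol | COc1cc(cc(OC)c1OC)[C@H](O)[C@H](C)[C@H](CO)Cc1cc(OC)c(OC)c(OS(=O)(=O)c2ccc(C)cc2)c1
F11 | step 11 | primary (C4) methanesulfonate of diol F10 | COc1cc(cc(OC)c1OC)[C@H](O)[C@H](C)[C@H](COS(C)(=O)=O)Cc1cc(OC)c(OC)c(OS(=O)(=O)c2ccc(C)cc2)c1
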